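## Retrosynthetic overview

1. Target 9 comes from dibenzyl-protected 8 by neutral hydrogenolysis. CO2H and ArOH are unmasked last, so a free acid never meets a free side-chain OH and no lactone can form.
2. Key disconnection is the C2'–OAc bond. 8 comes from the E-styrene 7 and acetic acid by enantioselective anti-Markovnikov hydroacetoxylation, which sets the only stereocentre.
3. 7 comes from the racemic dihydroisocoumarin 5 by base-induced β-elimination (lactone opening) and double benzylation in one pot.
4. 5 comes from lateral lithiation of toluate 1 and addition to dodecanal 2, the only C–C bond formation.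
5. Rings: the arene is bought. The lactone ring is formed in step 1 only as an olefination device and is opened again in step 2. No ring is built in the target.

Assumption: 1 (sparassol, methyl everninate) is bought as a catalogue chemical, and because the facial bias of the new catalyst cannot be predicted, the IDPi antipode used is the one that a test run shows to give the (R)-acetate (both antipodes derive from (R)- or (S)-BINOL).

## Route

Step 1
Reactants: 1 methyl 2-hydroxy-4-methoxy-6-methylbenzoate; 2 dodecanal
Product: 5 (±)-8-hydroxy-6-methoxy-3-undecyl-3,4-dihydro-1H-isochromen-1-one, via dilithio dianion 3 (not isolated), via dilithium aldolate 4 (not isolated)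
Conditions: LDA (2.4 equiv), THF, −78 °C, 1 h; then 2 (1.2 equiv), −78 °C to rt; 1 M HCl
Reagents that add atoms: none
Why: Lateral (benzylic) lithiation of the o-toluate gives a phenoxide/benzylic dianion that adds 1,2 to the aldehyde (aldol-type addition), and the alkoxide closes onto the neighbouring ester (lactonisation, completed on acidic work-up); the stereocentre formed here is racemic and is erased in step 2.

Step 2
Reactants: 5 (±)-8-hydroxy-6-methoxy-3-undecyl-3,4-dihydro-1H-isochromen-1-one
Product: 7 benzyl 2-(benzyloxy)-4-methoxy-6-[(1E)-tridec-1-en-1-yl]benzoate, via dipotassium alkenylsalicylate 6 (not isolated)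
Conditions: KOtBu (2.4 equiv), DMSO, rt, 2 h; then BnBr (2.8 equiv), rt
Reagents that add atoms: benzyl bromide BrCc1ccccc1
Why: The C4–H is benzylic and activated by the ortho carbonyl, so base triggers E1cB/anti-E2 β-elimination of the carboxylate to the conjugated E-alkene (pseudo-equatorial undecyl ends up trans to the aryl group), and the dianion is then capped by SN2 benzylation of carboxylate and phenoxide (Williamson type).

Step 3
Reactants: 7 benzyl 2-(benzyloxy)-4-methoxy-6-[(1E)-tridec-1-en-1-yl]benzoate
Product: 8 benzyl 2-[(2R)-2-(acetyloxy)tridecyl]-6-(benzyloxy)-4-methoxybenzoate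
Conditions: [9-mesityl-10-phenylacridinium][IDPi] (5 mol %, the enantiomer that gives (R)-8), (PhS)2 (10 mol %), AcOH (10 equiv), PhMe/CH2Cl2 4:1, 450 nm LED, −40 °C
Reagents that add atoms: acetic acid CC(=O)O
Why: Proposed new method: enantioselective intermolecular anti-Markovnikov hydroacetoxylation by counteranion-directed photoredox catalysis. The excited acridinium oxidises the electron-rich styrene to its radical cation, which in the non-polar medium stays paired with the confined chiral imidodiphosphorimidate anion (the only anion present, since AcOH is far too weak an acid to displace it). AcOH, hydrogen-bonded to a basic site of that anion, attacks the distal alkene carbon because this leaves the spin benzylic, while the anion takes up the proton, so the C–O bond and the (R)-centre form inside the chiral pocket. PhSH then delivers H to the benzylic radical, PhS• reoxidises the acridinyl radical, and the thiolate is reprotonated by IDPi–H, closing both cycles. The closest known reaction types are the racemic acridinium/thiol anti-Markovnikov hydroacyloxylation of β-alkylstyrenes and the asymmetric counteranion-directed photoredox cycloadditions of styrene radical cations (C–C bond formation only).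

Step 4
Reactants: 8 benzyl 2-[(2R)-2-(acetyloxy)tridecyl]-6-(benzyloxy)-4-methoxybenzoate
Product: 9 2-[(2R)-2-(acetyloxy)tridecyl]-6-hydroxy-4-methoxybenzoic acid (target)
Conditions: H2 (1 atm), 10 % Pd/C, EtOAc, rt
Reagents that add atoms: none
Why: Catalytic hydrogenolysis cleaves the benzyl ester and the benzyl aryl ether under neutral conditions, while the acetate is homobenzylic rather than benzylic, so its C–O bond and the stereocentre stay untouched and no free alcohol appears that could lactonise.

## Compound list

1 | methyl 2-hydroxy-4-methoxy-6-methylbenzoate (sparassol) | COC(=O)c1c(C)cc(OC)cc1O | starting material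
2 | dodecanal | CCCCCCCCCCCC=O | starting material
3 | dilithio dianion of 1 (lithium phenoxide plus benzylic carbanion) | [Li+].[Li+].[CH2-]c1cc(OC)cc([O-])c1C(=O)OC | intermediate
4 | dilithium salt (alkoxide, phenoxide) of (±)-methyl 2-hydroxy-6-(2-hydroxytridecyl)-4-methoxybenzoate | [Li+].[Li+].CCCCCCCCCCCC([O-])Cc1cc(OC)cc([O-])c1C(=O)OC | intermediate
5 | (±)-8-hydroxy-6-methoxy-3-undecyl-3,4-dihydro-1H-isochromen-1-one | CCCCCCCCCCCC1Cc2cc(OC)cc(O)c2C(=O)O1 | intermediate
6 | dipotassium 4-methoxy-2-oxido-6-[(1E)-tridec-1-en-1-yl]benzoate | [K+].[K+].CCCCCCCCCCC/C=C/c1cc(OC)cc([O-])c1C(=O)[O-] | intermediate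
7 | benzyl 2-(benzyloxy)-4-methoxy-6-[(1E)-tridec-1-en-1-yl]benzoate | CCCCCCCCCCC/C=C/c1cc(OC)cc(OCc2ccccc2)c1C(=O)OCc1ccccc1 | intermediate
8 | benzyl 2-[(2R)-2-(acetyloxy)tridecyl]-6-(benzyloxy)-4-methoxybenzoate | CCCCCCCCCCC[C@H](Cc1cc(OC)cc(OCc2ccccc2)c1C(=O)OCc1ccccc1)OC(C)=O | intermediate
9 | 2-[(2R)-2-(acetyloxy)tridecyl]-6-hydroxy-4-methoxybenzoic acid (CNP0269024.1) | CCCCCCCCCCC[C@H](Cc1cc(OC)cc(O)c1C(=O)O)OC(C)=O | target

## Step count and risks

Total step count: 4. Longest linear sequence: 4.

**Risk 1, step 3 (the proposed new step).**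
- What can go wrong:
  - The ee may be low.
  - The ortho ester carbonyl may trap the radical cation and give lactone with loss of benzyl.
  - The radical cation may dimerise.
- The fallback uses known chemistry, sets out from 7 and returns at 8.
- Shi asymmetric epoxidation of the E-alkene uses the D-fructose-derived ketone, Oxone, K2CO3 buffer and MeCN/dimethoxymethane at 0 °C. This ketone gives R,R epoxides from trans-β-alkylstyrenes, here benzyl 2-(benzyloxy)-4-methoxy-6-[(2R,3R)-3-undecyloxiran-2-yl]benzoate F1.
- Titanocene(III) reductive opening of Nugent–RajanBabu type follows (Cp2TiCl2 cat., Mn, collidine·HCl, 1,4-cyclohexadiene, THF). It breaks only the benzylic C–O bond through the benzylic radical and keeps the C2'–O bond. The product is benzyl 2-(benzyloxy)-6-[(2R)-2-hydroxytridecyl]-4-methoxybenzoate F2.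
- F2 is acetylated at once (Ac2O, pyridine, DMAP, 0 °C) to 8.

**Risk 2, step 2.**
- The phenoxide form of 5 may resist elimination, or tert-butoxide may attack the lactone carbonyl.
- The fallback replaces the lactone elimination by stepwise activation of the alcohol. It sets out from 5 and returns at 7.
- Saponification (KOH, aq. THF/MeOH, then evaporation to dryness) gives dipotassium (±)-2-(2-hydroxytridecyl)-4-methoxy-6-oxidobenzoate F3.
- BnBr in DMF gives (±)-benzyl 2-(benzyloxy)-6-(2-hydroxytridecyl)-4-methoxybenzoate F4.
- MsCl/Et3N gives (±)-benzyl 2-(benzyloxy)-4-methoxy-6-[2-(methylsulfonyloxy)tridecyl]benzoate F5.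
- DBU in toluene at 80 °C effects E2 elimination toward conjugation to give 7.

**Risk 3, step 1.**
- The basic benzylic anion may enolise dodecanal, or the toluate may self-condense.
- The fallback swaps carbanion chemistry for C–H activation. It sets out from 2 and returns at 5.
- Corey–Chaykovsky methylenation of 2 (Me3S+ I−, NaH, DMSO/THF) gives (±)-2-undecyloxirane F6.
- F6 is used in the carboxylate-directed Pd(II)-catalysed ortho-C–H alkylation of bought 2-hydroxy-4-methoxybenzoic acid (COc1ccc(C(=O)O)c(O)c1). Conditions are Pd(OAc)2, N-acetyl-tert-leucine, KOAc and HFIP at 75 °C.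
- The only free ortho position is alkylated at the terminal epoxide carbon, and the hydroxy acid lactonises in situ to 5.

## Further compounds

F1 | step 3 | benzyl 2-(benzyloxy)-4-methoxy-6-[(2R,3R)-3-undecyloxiran-2-yl]benzoate | CCCCCCCCCCC[C@H]1O[C@@H]1c2cc(OC)cc(OCc3ccccc3)c2C(=O)OCc4ccccc4
F2 | step 3 | benzyl 2-(benzyloxy)-6-[(2R)-2-hydroxytridecyl]-4-methoxybenzoate | CCCCCCCCCCC[C@H](Cc1cc(OC)cc(OCc2ccccc2)c1C(=O)OCc1ccccc1)O
F3 | step 2 | dipotassium (±)-2-(2-hydroxytridecyl)-4-methoxy-6-oxidobenzoate | [K+].[K+].CCCCCCCCCCCC(O)Cc1cc(OC)cc([O-])c1C(=O)[O-]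
F4 | step 2 | (±)-benzyl 2-(benzyloxy)-6-(2-hydroxytridecyl)-4-methoxybenzoate | CCCCCCCCCCCC(O)Cc1cc(OC)cc(OCc2ccccc2)c1C(=O)OCc1ccccc1
F5 | step 2 | (±)-benzyl 2-(benzyloxy)-4-methoxy-6-[2-(methylsulfonyloxy)tridecyl]benzoate | CCCCCCCCCCCC(OS(C)(=O)=O)Cc1cc(OC)cc(OCc2ccccc2)c1C(=O)OCc1ccccc1
F6 | step 1 | (±)-2-undecyloxirane (1,2-epoxytridecane) | CCCCCCCCCCCC1CO1
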